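## Retrosynthetic overview
1. Ester C–O bond: Gentiside H ⇒ (S)-18-methylicosan-1-ol + 2,3-bis(benzyloxy)benzoic acid. The forward steps are a Steglich esterification and a final hydrogenolysis.
2. The alcohol ⇒ ω-hydroxy ketone carrying C=O at chain carbon C15, removed by Wolff–Kishner reduction. The ketone ⇒ α-acylated benzyl ester, by hydrogenolysis and decarboxylation.
3. Key C14–C15 bond: crossed Claisen condensation. The lithium enolate of benzyl 15-(benzyloxy)pentadecanoate (from ω-pentadecalactone) is acylated by (S)-4-methylhexanoyl chloride.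
4. (S)-4-Methylhexanoyl chloride ⇒ (S)-2-methylbutan-1-ol (chiral pool) by tosylate/malonic ester homologation. This alcohol supplies the only stereocentre, which is never touched.
5. No ring is formed. The benzene ring is bought as 2,3-dihydroxybenzoic acid.

Assumption: the SMILES is read as 17 CH2 groups between the stereocentre and the ester oxygen with (S) configuration, i.e. (18S)-18-methylicosyl 2,3-dihydroxybenzoate, and commercial (S)-(−)-2-methylbutan-1-ol of ≥98% ee is used.

## Route

Step 1
Reactants: 1 (S)-2-methylbutan-1-ol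
Product: 2 (S)-2-methylbutyl 4-methylbenzenesulfonate
Conditions: TsCl (1.2 equiv), Et3N (1.5 equiv), DMAP (5 mol %), CH2Cl2, 0 °C to rt, 12 h
Reagents that add atoms: p-toluenesulfonyl chloride, Cc1ccc(cc1)S(=O)(=O)Cl
Why: O-sulfonylation (tosylation) reacts only at oxygen, so the C–O bond and the adjacent stereocentre stay intact, unlike HBr/PBr3 brominations, which can erode ee.

Step 2
Reactants: 2 (S)-2-methylbutyl 4-methylbenzenesulfonate; 3 diethyl malonate
Product: 5 diethyl (S)-(2-methylbutyl)malonate, via sodium malonate enolate 4 (not isolated)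
Conditions: 3 (1.5 equiv), NaH (1.4 equiv), THF/DMF 1:1, 0 °C to rt until H2 evolution ends; then 2 (1.0 equiv), 75 °C, 18 h
Reagents that add atoms: none
Why: In this malonic ester synthesis the weakly basic malonate anion displaces the primary tosylate by SN2 at CH2, excess malonate suppresses dialkylation, and the stereocentre next to the reacting carbon is retained.

Step 3
Reactants: 5 diethyl (S)-(2-methylbutyl)malonate
Product: 7 (S)-(2-methylbutyl)malonic acid, via dipotassium malonate salt 6 (not isolated)
Conditions: KOH (4 equiv), EtOH/H2O 1:1, reflux, 4 h; then conc. HCl to pH 1, 0 °C, extraction (Et2O)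
Reagents that add atoms: potassium hydroxide, [K+].[OH-]
Why: Saponification of both unhindered ethyl esters is quantitative, and the stereocentre is not alpha to a carbonyl, so base cannot epimerise it.

Step 4
Reactants: 7 (S)-(2-methylbutyl)malonic acid
Product: 8 (S)-4-methylhexanoic acid
Conditions: neat, 175 °C, 2 h (until gas evolution stops); vacuum distillation
Reagents that add atoms: none
Why: Thermal decarboxylation of a malonic acid through the cyclic six-membered transition state needs no reagent and leaves the gamma stereocentre untouched.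

Step 5
Reactants: 8 (S)-4-methylhexanoic acid
Product: 9 (S)-4-methylhexanoyl chloride
Conditions: (COCl)2 (1.3 equiv), DMF (1 mol %), CH2Cl2, 0 °C to rt, 2 h; evaporate, bulb-to-bulb distillation
Reagents that add atoms: oxalyl chloride, O=C(Cl)C(=O)Cl
Why: Vilsmeier-catalysed acid chloride formation gives only gaseous by-products, so the acyl donor is obtained pure and acid-free for the enolate step.

Step 6
Reactants: 10 ω-pentadecalactone (oxacyclohexadecan-2-one)
Product: 12 ω-hydroxypentadecanoic acid (15-hydroxypentadecanoic acid), via sodium hydroxy carboxylate 11 (not isolated)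
Conditions: NaOH (3 equiv), EtOH/H2O 4:1, reflux, 3 h; then 2 M HCl to pH 2, filter, dry
Reagents that add atoms: sodium hydroxide, [Na+].[OH-]
Why: Saponification of the macrolactone is irreversible because the carboxylate forms, and the hydroxy acid crystallises on acidification.

Step 7
Reactants: 12 ω-hydroxypentadecanoic acid
Product: 14 benzyl 15-hydroxypentadecanoate, via potassium hydroxy carboxylate 13 (not isolated)
Conditions: KHCO3 (1.5 equiv), BnBr (1.1 equiv), DMF, 40 °C, 16 h
Reagents that add atoms: benzyl bromide, BrCc1ccccc1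
Why: In this carboxylate O-alkylation (SN2) bicarbonate deprotonates only the acid, so benzylation is chemoselective for the carboxylate and the alcohol stays free.

Step 8
Reactants: 14 benzyl 15-hydroxypentadecanoate
Product: 15 benzyl 15-(benzyloxy)pentadecanoate
Conditions: BnOC(=NH)CCl3 (1.5 equiv), TfOH (5 mol %), CH2Cl2/cyclohexane 1:2, 0 °C to rt, 4 h
Reagents that add atoms: benzyl 2,2,2-trichloroacetimidate, N=C(OCc1ccccc1)C(Cl)(Cl)Cl
Why: Acid-catalysed trichloroacetimidate benzylation etherifies the primary alcohol without generating an alkoxide, which would transesterify and oligomerise the hydroxy ester.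

Step 9 (key C–C bond)
Reactants: 15 benzyl 15-(benzyloxy)pentadecanoate; 9 (S)-4-methylhexanoyl chloride
Product: 18 benzyl 15-(benzyloxy)-2-[(4S)-4-methylhexanoyl]pentadecanoate (C2 epimer mixture), via lithium ester enolate 16 (not isolated), via lithium ketoester enolate 17 (not isolated)
Conditions: LDA (2.05 equiv, commercial 2 M solution), THF, −78 °C; add 15 (2.1 equiv) dropwise, 45 min; then 9 (1.0 equiv) in THF, −78 °C, 1 h; sat. aq NH4Cl; chromatography (one equivalent of 15 is recovered)
Reagents that add atoms: none
Why: In this crossed Claisen condensation (acid chloride variant) LDA forms the ester enolate completely before it meets the highly reactive acyl chloride, a second equivalent of enolate removes the acidic proton of the product, the new alpha centre is an irrelevant epimer mixture erased in step 10, and the remote (S) centre is untouched.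

Step 10
Reactants: 18 benzyl 15-(benzyloxy)-2-[(4S)-4-methylhexanoyl]pentadecanoate
Product: 20 (3S)-20-hydroxy-3-methylicosan-6-one, via hydroxy ketoacid 19 (not isolated)
Conditions: H2 (1 atm), 10% Pd/C, EtOH/EtOAc 1:1, rt, 16 h; filter (Celite), concentrate; toluene, 90 °C, 1 h
Reagents that add atoms: none
Why: Neutral hydrogenolysis cleaves both O-benzyl groups, the freed beta-keto acid decarboxylates through a cyclic transition state with no base present to cause retro-Claisen cleavage, and the aliphatic ketone is inert to Pd/C at 1 atm.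

Step 11
Reactants: 20 (3S)-20-hydroxy-3-methylicosan-6-one
Product: 22 (18S)-18-methylicosan-1-ol, via ketone hydrazone 21 (not isolated)
Conditions: N2H4·H2O (10 equiv), KOH (6 equiv), diethylene glycol, 130 °C, 2 h; distil off H2O/N2H4; 200 °C, 4 h
Reagents that add atoms: none
Why: The Wolff–Kishner reduction (Huang-Minlon procedure) is the classical deoxygenation of long-chain ketones, it tolerates the free primary alcohol, and the stereocentre is gamma to the carbonyl and so cannot enolise.

Step 12
Reactants: 23 pyrocatechuic acid (2,3-dihydroxybenzoic acid)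
Product: 24 benzyl 2,3-bis(benzyloxy)benzoate
Conditions: BnBr (3.5 equiv), K2CO3 (4 equiv), DMF, 60 °C, 16 h
Reagents that add atoms: benzyl bromide, BrCc1ccccc1
Why: Exhaustive Williamson-type O-benzylation with excess reagent and heat also alkylates the hydrogen-bonded 2-OH and gives one fully protected product.

Step 13
Reactants: 24 benzyl 2,3-bis(benzyloxy)benzoate
Product: 26 O,O'-dibenzyl-2,3-dihydroxybenzoic acid [2,3-bis(benzyloxy)benzoic acid], via sodium dibenzyloxybenzoate 25 (not isolated)
Conditions: 5 M aq NaOH (5 equiv), THF/MeOH 1:1, reflux, 4 h; then 2 M HCl to pH 2, filter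
Reagents that add atoms: sodium hydroxide, [Na+].[OH-]
Why: Saponification cleaves only the ester because aryl benzyl ethers are inert to hydroxide.

Step 14
Reactants: 22 (18S)-18-methylicosan-1-ol; 26 2,3-bis(benzyloxy)benzoic acid
Product: 28 (18S)-18-methylicosyl 2,3-bis(benzyloxy)benzoate, via dicyclohexyl O-acylisourea 27 (not isolated)
Conditions: 26 (1.2 equiv), DCC (1.3 equiv), DMAP (0.2 equiv), CH2Cl2, 0 °C to rt, 16 h; filter, chromatography
Reagents that add atoms: none
Why: Steglich esterification joins the primary alcohol to the ortho-substituted acid under neutral conditions, DMAP acyl transfer outruns N-acylurea formation, and the masked catechol cannot compete as a nucleophile.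

Step 15
Reactants: 28 (18S)-18-methylicosyl 2,3-bis(benzyloxy)benzoate
Product: 29 Gentiside H [(18S)-18-methylicosyl 2,3-dihydroxybenzoate]
Conditions: H2 (1 atm), 10% Pd/C, EtOAc/EtOH 1:1, rt, 4 h; filter under N2, concentrate
Reagents that add atoms: none
Why: Catalytic hydrogenolysis removes the two aryl benzyl ethers, while the non-benzylic alkyl ester, the arene and the saturated chain with its (S) centre are unaffected.

## Compound list
1 | (S)-2-methylbutan-1-ol | CC[C@H](C)CO | starting material
2 | (S)-2-methylbutyl 4-methylbenzenesulfonate | CC[C@H](C)COS(=O)(=O)c1ccc(C)cc1 | intermediate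
3 | diethyl malonate | CCOC(=O)CC(=O)OCC | starting material
4 | sodium malonate enolate (not isolated) | CCOC(=O)C=C([O-])OCC.[Na+] | intermediate
5 | diethyl (S)-(2-methylbutyl)malonate | CC[C@H](C)CC(C(=O)OCC)C(=O)OCC | intermediate
6 | dipotassium (S)-(2-methylbutyl)malonate (not isolated) | CC[C@H](C)CC(C(=O)[O-])C(=O)[O-].[K+].[K+] | intermediate
7 | (S)-(2-methylbutyl)malonic acid | CC[C@H](C)CC(C(=O)O)C(=O)O | intermediate
8 | (S)-4-methylhexanoic acid | CC[C@H](C)CCC(=O)O | intermediate
9 | (S)-4-methylhexanoyl chloride | CC[C@H](C)CCC(=O)Cl | intermediate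
10 | ω-pentadecalactone (oxacyclohexadecan-2-one) | O=C1CCCCCCCCCCCCCCO1 | starting material
11 | sodium 15-hydroxypentadecanoate (not isolated) | [Na+].[O-]C(=O)CCCCCCCCCCCCCCO | intermediate
12 | 15-hydroxypentadecanoic acid | OC(=O)CCCCCCCCCCCCCCO | intermediate
13 | potassium 15-hydroxypentadecanoate (not isolated) | [K+].[O-]C(=O)CCCCCCCCCCCCCCO | intermediate
14 | benzyl 15-hydroxypentadecanoate | O=C(OCc1ccccc1)CCCCCCCCCCCCCCO | intermediate
15 | benzyl 15-(benzyloxy)pentadecanoate | O=C(OCc1ccccc1)CCCCCCCCCCCCCCOCc1ccccc1 | intermediate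
16 | lithium enolate of 15 (not isolated) | [Li+].[O-]C(OCc1ccccc1)=CCCCCCCCCCCCCCOCc1ccccc1 | intermediate
17 | lithium enolate of 18 (not isolated) | [Li+].CC[C@H](C)CCC([O-])=C(CCCCCCCCCCCCCOCc1ccccc1)C(=O)OCc1ccccc1 | intermediate
18 | benzyl 15-(benzyloxy)-2-[(4S)-4-methylhexanoyl]pentadecanoate (C2 epimers) | CC[C@H](C)CCC(=O)C(CCCCCCCCCCCCCOCc1ccccc1)C(=O)OCc1ccccc1 | intermediate
19 | 15-hydroxy-2-[(4S)-4-methylhexanoyl]pentadecanoic acid (not isolated) | CC[C@H](C)CCC(=O)C(CCCCCCCCCCCCCO)C(=O)O | intermediate
20 | (3S)-20-hydroxy-3-methylicosan-6-one | CC[C@H](C)CCC(=O)CCCCCCCCCCCCCCO | intermediate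
21 | hydrazone of 20 (not isolated) | CC[C@H](C)CCC(=NN)CCCCCCCCCCCCCCO | intermediate
22 | (18S)-18-methylicosan-1-ol | CC[C@H](C)CCCCCCCCCCCCCCCCCO | intermediate
23 | 2,3-dihydroxybenzoic acid | OC(=O)c1cccc(O)c1O | starting material
24 | benzyl 2,3-bis(benzyloxy)benzoate | O=C(OCc1ccccc1)c1cccc(OCc2ccccc2)c1OCc1ccccc1 | intermediate
25 | sodium 2,3-bis(benzyloxy)benzoate (not isolated) | [Na+].[O-]C(=O)c1cccc(OCc2ccccc2)c1OCc1ccccc1 | intermediate
26 | 2,3-bis(benzyloxy)benzoic acid | OC(=O)c1cccc(OCc2ccccc2)c1OCc1ccccc1 | intermediate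
27 | O-acylisourea from 26 and DCC (not isolated) | O=C(OC(=NC1CCCCC1)NC1CCCCC1)c1cccc(OCc2ccccc2)c1OCc1ccccc1 | intermediate
28 | (18S)-18-methylicosyl 2,3-bis(benzyloxy)benzoate | CC[C@H](C)CCCCCCCCCCCCCCCCCOC(=O)c1cccc(OCc2ccccc2)c1OCc1ccccc1 | intermediate
29 | Gentiside H, (18S)-18-methylicosyl 2,3-dihydroxybenzoate | CC[C@H](C)CCCCCCCCCCCCCCCCCOC(=O)c1cccc(O)c1O | target

## Summary
Total step count: 15.
Longest linear sequence: 10 steps (steps 1–5, 9–11, 14, 15).

Three steps most likely to fail:

**Step 9 (crossed Claisen).** The risks are O-acylation, ketene formation from 9 and self-condensation of 15. The fallback sets out from 9 and 15 and returns at 18, replacing the acylation by an aldol addition followed by oxidation.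
- Compound 9 is reduced with LiAlH(Ot-Bu)3 (THF, −78 °C) to (S)-4-methylhexanal F1.
- F1 (1.0 equiv) is added at −78 °C to enolate 16 (1.1 equiv, made from 15 with LDA as before). This gives the lithium aldolate F2.
- An NH4Cl quench gives benzyl 15-(benzyloxy)-2-[(4S)-1-hydroxy-4-methylhexyl]pentadecanoate F3, an irrelevant diastereomer mixture.
- Dess–Martin periodinane (NaHCO3, CH2Cl2, rt) oxidises the carbinol to the beta-keto ester 18.
- The aldehyde acceptor cannot over-react, and only one equivalent of enolate is needed.

**Step 11 (Wolff–Kishner).** The risks are azine formation, incomplete conversion and poor solubility of the waxy substrate. The fallback sets out from 20 and returns at 22.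
- Ethane-1,2-dithiol (1.5 equiv) and BF3·OEt2 (CH2Cl2, 0 °C to rt) convert the ketone into 14-{2-[(3S)-3-methylpentyl]-1,3-dithiolan-2-yl}tetradecan-1-ol F4.
- Raney nickel (EtOH, reflux; Mozingo reduction) desulfurises F4 to 22.
- The sequence uses no strong base or high temperature, and the free alcohol is tolerated in both operations.

**Step 2 (SN2 on a beta-branched tosylate).** The risks are slow substitution and competing elimination. The fallback sets out from 1 and returns at 8, replacing steps 1–4 by an olefination.
- Anelli oxidation of 1 (TEMPO 1 mol %, KBr, NaOCl, CH2Cl2/H2O, 0 °C) gives (S)-2-methylbutanal F5.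
- F5 is used at once with benzyl (triphenylphosphoranylidene)acetate (CH2Cl2, rt). This Wittig olefination is base-free, so the alpha centre is not epimerised, and it gives benzyl (2E,4S)-4-methylhex-2-enoate F6.
- H2/Pd-C (EtOAc, rt) saturates the conjugated alkene and cleaves the benzyl ester in one operation to give 8.
- Pd can migrate the alkene toward the allylic stereocentre, so the ee of 8 is checked by chiral GC of its methyl ester before use.

## Further compounds
F1 | step 9 | (S)-4-methylhexanal | CC[C@H](C)CCC=O
F2 | step 9 | lithium aldolate of F3 | [Li+].CC[C@H](C)CCC([O-])C(CCCCCCCCCCCCCOCc1ccccc1)C(=O)OCc1ccccc1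
F3 | step 9 | benzyl 15-(benzyloxy)-2-[(4S)-1-hydroxy-4-methylhexyl]pentadecanoate | CC[C@H](C)CCC(O)C(CCCCCCCCCCCCCOCc1ccccc1)C(=O)OCc1ccccc1
F4 | step 11 | 14-{2-[(3S)-3-methylpentyl]-1,3-dithiolan-2-yl}tetradecan-1-ol | CC[C@H](C)CCC1(CCCCCCCCCCCCCCO)SCCS1
F5 | step 2 | (S)-2-methylbutanal | CC[C@H](C)C=O
F6 | step 2 | benzyl (2E,4S)-4-methylhex-2-enoate | CC[C@H](C)/C=C/C(=O)OCc1ccccc1
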